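The target's only ring, in carotenoid numbering, is the cyclopentane C2–C6: tertiary hydroxyl on C5, polyene (C7 onward) on C6, isopropenyl (C1, C16, C17) on C2. Because C6 is allylic to the whole polyene and C2 lies four bonds away, the ring is cut at C2–C6, leading back to acyclic cis-(5S,6R)-5,6-epoxy-5,6-dihydrolycopene. One Lewis-acid operation opens the oxirane at C6, forms C2–C6, sets C2 and C6 from the single Sharpless-derived epoxide and unveils the isopropenyl group. The precursor is joined at C7=C8 by Wittig reaction of a nerol-derived epoxy aldehyde with a C30 polyenyl phosphonium salt built from geranyl bromide and crocetindialdehyde.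

Key step: step 8

Remark: locants are those of the target in carotenoid numbering (primed for the acyclic half) for every intermediate, and crocetindialdehyde is taken as a purchasable C20 building block.

Step 1
Reactants: 1 geranyl bromide, (2E)-1-bromo-3,7-dimethylocta-2,6-diene
Product: 2 diethyl [(2E)-3,7-dimethylocta-2,6-dien-1-yl]phosphonate
Conditions: P(OEt)3 (1.3 equiv), neat, 130 °C, EtBr distilled off
Reagents that add atoms: triethyl phosphite, CCOP(OCC)OCC
Why: Michaelis–Arbuzov reaction at the primary allylic bromide (SN2 by phosphorus, then loss of bromoethane), which leaves the 2E double bond untouched.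

Step 2
Reactants: 2 diethyl geranylphosphonate; 3 crocetindialdehyde, (all-E)-2,6,11,15-tetramethylhexadeca-2,4,6,8,10,12,14-heptaenedial (2.5 equiv)
Product: 5 apo-8'-lycopenal (all-E C30 aldehyde; aldehyde carbon is C8), via potassium phosphonate carbanion 4 (not isolated)
Conditions: KN(SiMe3)2, THF, −78 °C; then added to 3 in THF, −40 °C → rt, dark, Ar
Reagents that add atoms: none
Why: Horner–Wadsworth–Emmons olefination with an allyl-stabilised phosphonate carbanion should give the (E)-C7'=C8' bond through reversible addition and syn-elimination, while the excess of 3 and the lower electrophilicity of the chain-extended product aldehyde should hold the reaction at mono-olefination.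

Step 3
Reactants: 5 apo-8'-lycopenal
Product: 6 apo-8'-lycopenol, the all-E C30 primary allylic alcohol (hydroxyl on C8)
Conditions: NaBH4, MeOH/THF, 0 °C, dark
Reagents that add atoms: none
Why: Borohydride 1,2-reduction of the aldehyde, which for extended polyenals is faster than conjugate reduction and leaves every double bond in place.

Step 4
Reactants: 6 apo-8'-lycopenol
Product: 7 (apo-8'-lycopenyl)triphenylphosphonium bromide (phosphorus on C8)
Conditions: PPh3·HBr, MeOH/CH2Cl2, 0 °C → rt, dark; crystallisation
Reagents that add atoms: triphenylphosphine hydrobromide, [Br-].[PH+](c1ccccc1)(c1ccccc1)c1ccccc1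
Why: SN1-type phosphonium salt formation, in which HBr ionises the polyenylic alcohol and PPh3 captures the delocalised cation at the unhindered terminal carbon C8, the position that keeps the whole polyene conjugated.

Step 5
Reactants: 8 nerol, (2Z)-3,7-dimethylocta-2,6-dien-1-ol
Product: 9 (2R,3S)-2,3-epoxynerol, [(2R,3S)-3-methyl-3-(4-methylpent-3-en-1-yl)oxiran-2-yl]methanol (cis-oxirane)
Conditions: Ti(OiPr)4 (10 mol%), D-(−)-diethyl tartrate (12 mol%), t-BuOOH, 4 Å molecular sieves, CH2Cl2, −20 °C
Reagents that add atoms: tert-butyl hydroperoxide, CC(C)(C)OO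
Why: Katsuki–Sharpless asymmetric epoxidation of the titanium-bound allylic alcohol delivers oxygen syn to the Z alkene (hence the cis-oxirane) on the face dictated by the D-(−)-tartrate, which should set C2 as R and C3 as S (C6 and C5 of the target), while the isolated 6,7-alkene, lacking a directing hydroxyl, is left alone.

Step 6
Reactants: 9 (2R,3S)-2,3-epoxynerol
Product: 10 (2S,3S)-3-methyl-3-(4-methylpent-3-en-1-yl)oxirane-2-carbaldehyde (same spatial arrangement as 9)
Conditions: 2,2,6,6-tetramethylpiperidin-1-oxyl (10 mol%), PhI(OAc)2, CH2Cl2, 0 °C → rt; used at once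
Reagents that add atoms: none
Why: Oxoammonium-mediated oxidation of the primary alcohol stops at the aldehyde under near-neutral conditions and the oxirane carbons cannot enolise, so both stereocentres persist (the descriptor at C2 changes only because the substituent priorities change).

Step 7
Reactants: 7 (apo-8'-lycopenyl)triphenylphosphonium bromide; 10 epoxy aldehyde
Product: 12 (5S,6R)-5,6-epoxy-5,6-dihydro-ψ,ψ-carotene (cis-oxirane; all-E), via polyenylidene phosphorane 11 (not isolated)
Conditions: NaN(SiMe3)2, THF, −78 °C; then 10, −78 → 0 °C, dark, Ar; Et3N-deactivated neutral alumina, crystallisation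
Reagents that add atoms: none
Why: Wittig olefination with a polyenyl ylide whose charge is spread over the conjugated chain, so that equilibration of the adducts should favour the (E)-C7=C8 alkene, while the cold, basic, aprotic medium leaves the oxirane (C5, C6) untouched.

Step 8
Reactants: 12 (5S,6R)-5,6-epoxy-5,6-dihydro-ψ,ψ-carotene
Product: 13 target, (2S,5S,6R)-1,16-didehydro-1,2,5,6-tetrahydro-2,6-cyclo-ψ,ψ-caroten-5-ol (C5 hydroxyl cis to the C6 polyenyl chain, C2 isopropenyl trans to both)
Conditions: Sc(OTf)3 (scandium tris(trifluoromethanesulfonate), 10 mol%), 2,6-di-tert-butylpyridine (1.5 equiv), 4 Å molecular sieves, CH2Cl2, −78 → −40 °C, dark, Ar; Et3N quench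
Reagents that add atoms: none
Why: Sc(OTf)3 binds the oxirane oxygen and the C6–O bond, allylic to the whole decaene, stretches while the tertiary C5–O bond holds; the C1=C2 alkene then bonds through C2 to C6 on the side opposite the leaving oxygen, and the tertiary C1 cation gives up a C16 methyl proton to the hindered pyridine, which passes it on to the C5 alkoxide so that scandium is released. The closest known reaction type is the epoxide-initiated cation–olefin cyclisation, here in the form of the acid-promoted rearrangement of acyclic carotenoid 5,6-epoxides to 2,6-cyclo end groups. The one ring closed, cyclopentane C2–C3–C4–C5–C6, forms exo with respect to the alkene (C1 stays outside) and endo with respect to the oxirane (C5 and C6 both end in the ring), a formally 5-endo opening that is feasible only because C6 carries much cationic character. C6 is set by inversion of the (6R) oxirane carbon, which with the cis geometry of the epoxide leaves the polyenyl chain cis to the C5 hydroxyl, and C2 is set by an envelope transition state that keeps the isopropylidene terminus pseudo-equatorial and anti to the polyenyl chain (C5 is inherited from step 5). The step needs anti opening without a free polyenyl cation, C-alkylation at C6 instead of oxygen return to C8 or a 1,2-shift, and loss of a methyl instead of the ring proton: the cold, weakly ionising medium and a catalytic Lewis acid with non-nucleophilic counter-ions serve the first two, and the bulky base, the six methyl hydrogens and the allylic strain that an isopropylidene group would suffer against C6 serve the third. The hydroxyl ends trans to the C2 substituent and therefore cannot close an ether onto C1.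

Compound list
1 | geranyl bromide, (2E)-1-bromo-3,7-dimethylocta-2,6-diene | CC(C)=CCC/C(C)=C/CBr | starting material
2 | diethyl [(2E)-3,7-dimethylocta-2,6-dien-1-yl]phosphonate | CC(C)=CCC/C(C)=C/CP(=O)(OCC)OCC | intermediate
3 | crocetindialdehyde, (all-E)-2,6,11,15-tetramethylhexadeca-2,4,6,8,10,12,14-heptaenedial | O=C/C(C)=C/C=C/C(C)=C/C=C/C=C(C)/C=C/C=C(C)/C=O | starting material
4 | potassium salt of the α-carbanion of 2 | CC(C)=CCC/C(C)=C/[CH-]P(=O)(OCC)OCC.[K+] | intermediate (not isolated)
5 | apo-8'-lycopenal, (all-E)-2,6,11,15,19,23-hexamethyltetracosa-2,4,6,8,10,12,14,16,18,22-decaenal | O=C/C(C)=C/C=C/C(C)=C/C=C/C=C(C)/C=C/C=C(C)/C=C/C=C(\C)CCC=C(C)C | intermediate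
6 | apo-8'-lycopenol, (all-E)-2,6,11,15,19,23-hexamethyltetracosa-2,4,6,8,10,12,14,16,18,22-decaen-1-ol | OC/C(C)=C/C=C/C(C)=C/C=C/C=C(C)/C=C/C=C(C)/C=C/C=C(\C)CCC=C(C)C | intermediate
7 | [(all-E)-2,6,11,15,19,23-hexamethyltetracosa-2,4,6,8,10,12,14,16,18,22-decaen-1-yl]triphenylphosphonium bromide | [Br-].c1ccccc1[P+](c1ccccc1)(c1ccccc1)C/C(C)=C/C=C/C(C)=C/C=C/C=C(C)/C=C/C=C(C)/C=C/C=C(\C)CCC=C(C)C | intermediate
8 | nerol, (2Z)-3,7-dimethylocta-2,6-dien-1-ol | CC(C)=CCC/C(C)=C\CO | starting material
9 | (2R,3S)-2,3-epoxynerol, [(2R,3S)-3-methyl-3-(4-methylpent-3-en-1-yl)oxiran-2-yl]methanol | CC(C)=CCC[C@]1(C)O[C@@H]1CO | intermediate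
10 | (2S,3S)-3-methyl-3-(4-methylpent-3-en-1-yl)oxirane-2-carbaldehyde | CC(C)=CCC[C@]1(C)O[C@@H]1C=O | intermediate
11 | triphenylphosphonium ylide of 7 (carbanion on C8) | c1ccccc1[P+](c1ccccc1)(c1ccccc1)[CH-]/C(C)=C/C=C/C(C)=C/C=C/C=C(C)/C=C/C=C(C)/C=C/C=C(\C)CCC=C(C)C | intermediate (not isolated)
12 | (5S,6R)-5,6-epoxy-5,6-dihydro-ψ,ψ-carotene, cis-oxirane, all-E | CC(C)=CCC[C@]1(C)O[C@@H]1/C=C/C(C)=C/C=C/C(C)=C/C=C/C=C(C)/C=C/C=C(C)/C=C/C=C(\C)CCC=C(C)C | intermediate
13 | (2S,5S,6R)-1,16-didehydro-1,2,5,6-tetrahydro-2,6-cyclo-ψ,ψ-caroten-5-ol | C=C(C)[C@H]1CC[C@](C)(O)[C@@H]1/C=C/C(C)=C/C=C/C(C)=C/C=C/C=C(C)/C=C/C=C(C)/C=C/C=C(\C)CCC=C(C)C | target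

Total step count: 8. Longest linear sequence: 6 steps (steps 1, 2, 3, 4, 7, 8).

Steps most likely to fail

1. Step 8. The oxirane may ionise to a free, long-lived polyenyl cation before the C–C bond forms, so that rotation about C5–C6 or reclosure erodes the configuration at C6. The C5 oxygen may return to C8 (furanoid rearrangement) or a 1,2-shift may occur. Proton loss may take the ring hydrogen at C2, or adventitious water may capture C1. The fallback sets out from nerol 8 and comes back at target 13; it keeps the C2–C6 closure but ends it on an allylsilane, a much stronger π-nucleophile that terminates by loss of silicon (allylsilane-terminated epoxide cyclisation, known chemistry). Nerol 8 is acetylated (Ac2O, pyridine) to neryl acetate F1. The more electron-rich 6,7-alkene is epoxidised with mCPBA to 6,7-epoxyneryl acetate F2, which periodic acid cleaves to the Z-configured acetoxy aldehyde F3. Wittig reaction with the β-silyl ylide F4 (prepared beforehand from ethyltriphenylphosphonium bromide, n-BuLi and (iodomethyl)trimethylsilane) gives the allylsilane acetate F5, whose new alkene geometry is immaterial, and K2CO3 in MeOH frees 8-(trimethylsilyl)nerol F6. Steps 5 to 7 are then repeated in the silylated series: Sharpless epoxidation with D-(−)-diethyl tartrate to the epoxy alcohol F7, Parikh–Doering oxidation to the epoxy aldehyde F8, and Wittig union with ylide 11 to the 16-(trimethylsilyl) epoxide F9. The buffered Lewis acid of step 8 at −78 °C should then close C2–C6 through the γ-carbon of the allylsilane. The β-silyl cation at C1 can only collapse to the C1=C16 alkene, and a K2CO3/MeOH work-up removes any silyl group passed to the C5 oxygen, giving 13.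

2. Step 7. The ylide solution may degrade the epoxy aldehyde, the E selectivity at C7=C8 may be incomplete, and the product may open on the adsorbent during removal of triphenylphosphine oxide. The fallback sets out from alcohol 6 and comes back at epoxide 12, replacing the ylide by a phosphonate carbanion. PBr3 with pyridine (Et2O, −20 °C) converts 6 into the polyenyl bromide F10, which is used at once in a Michaelis–Becker reaction with NaP(O)(OEt)2 (THF, 0 °C) to give the diethyl phosphonate F11. Deprotonation with NaN(SiMe3)2 (THF, −78 °C) gives the sodium phosphonate carbanion F12, and Horner–Wadsworth–Emmons olefination with aldehyde 10 should give 12 with the E preference typical of allylic phosphonates. The phosphate by-product is water-soluble, so little contact with adsorbents is needed.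

3. Step 2. A second olefination of the product aldehyde would lead to the symmetrical C40 polyene, and the sparingly soluble excess dialdehyde may be hard to separate and recover. The fallback sets out from dialdehyde 3 and comes back at aldehyde 5, making the desymmetrisation reversible before the C–C bond is formed. One equivalent of 2,2-dimethylpropane-1,3-diol with pyridinium p-toluenesulfonate (toluene, removal of water) gives, after separation, the monoacetal F13, while recovered 3 and bis-acetal are re-equilibrated. Carbanion 4 can olefinate F13 only once, giving the C30 acetal F14, which oxalic acid in wet acetone hydrolyses to 5.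

Further compounds
F1 | step 8 | neryl acetate, (2Z)-3,7-dimethylocta-2,6-dien-1-yl acetate | CC(C)=CCC/C(C)=C\COC(C)=O
F2 | step 8 | 6,7-epoxyneryl acetate (racemic at the oxirane carbon) | CC1(C)OC1CC/C(C)=C\COC(C)=O
F3 | step 8 | (2Z)-3-methyl-6-oxohex-2-en-1-yl acetate | O=CCC/C(C)=C\COC(C)=O
F4 | step 8 | [1-(trimethylsilyl)propan-2-ylidene]triphenylphosphorane | C[Si](C)(C)C[C-](C)[P+](c1ccccc1)(c1ccccc1)c1ccccc1
F5 | step 8 | (2Z)-3,7-dimethyl-8-(trimethylsilyl)octa-2,6-dien-1-yl acetate (6E/6Z mixture) | C[Si](C)(C)CC(C)=CCC/C(C)=C\COC(C)=O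
F6 | step 8 | (2Z)-3,7-dimethyl-8-(trimethylsilyl)octa-2,6-dien-1-ol | C[Si](C)(C)CC(C)=CCC/C(C)=C\CO
F7 | step 8 | [(2R,3S)-3-methyl-3-[4-methyl-5-(trimethylsilyl)pent-3-en-1-yl]oxiran-2-yl]methanol | C[Si](C)(C)CC(C)=CCC[C@]1(C)O[C@@H]1CO
F8 | step 8 | (2S,3S)-3-methyl-3-[4-methyl-5-(trimethylsilyl)pent-3-en-1-yl]oxirane-2-carbaldehyde | C[Si](C)(C)CC(C)=CCC[C@]1(C)O[C@@H]1C=O
F9 | step 8 | (5S,6R)-5,6-epoxy-16-(trimethylsilyl)-5,6-dihydro-ψ,ψ-carotene | C[Si](C)(C)CC(C)=CCC[C@]1(C)O[C@@H]1/C=C/C(C)=C/C=C/C(C)=C/C=C/C=C(C)/C=C/C=C(C)/C=C/C=C(\C)CCC=C(C)C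
F10 | step 7 | apo-8'-lycopenyl bromide (bromine on C8) | BrC/C(C)=C/C=C/C(C)=C/C=C/C=C(C)/C=C/C=C(C)/C=C/C=C(\C)CCC=C(C)C
F11 | step 7 | diethyl (apo-8'-lycopenyl)phosphonate | CCOP(=O)(OCC)C/C(C)=C/C=C/C(C)=C/C=C/C=C(C)/C=C/C=C(C)/C=C/C=C(\C)CCC=C(C)C
F12 | step 7 | sodium salt of the α-carbanion of F11 | [Na+].CCOP(=O)(OCC)[CH-]/C(C)=C/C=C/C(C)=C/C=C/C=C(C)/C=C/C=C(C)/C=C/C=C(\C)CCC=C(C)C
F13 | step 2 | crocetindialdehyde mono(2,2-dimethylpropane-1,3-diyl) acetal | CC1(C)COC(OC1)/C(C)=C/C=C/C(C)=C/C=C/C=C(C)/C=C/C=C(C)/C=O
F14 | step 2 | apo-8'-lycopenal 2,2-dimethylpropane-1,3-diyl acetal | CC1(C)COC(OC1)/C(C)=C/C=C/C(C)=C/C=C/C=C(C)/C=C/C=C(C)/C=C/C=C(\C)CCC=C(C)C
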